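## Structural features

The target 17 is 3-(4-hydroxyphenyl)-5-methoxy-4,7-diphenylbenzofuran-2,6-dione. A five-membered unsaturated lactone (O1, C2, C3, C3a, C7a) is fused along C3a–C7a to a six-membered carbocycle (C3a, C4, C5, C6, C7, C7a). That carbocycle is not benzenoid but a para-quinone methide, with C6=O in the ring and the C3=C3a double bond leading into the lactone. Every carbon of the six-membered ring is substituted: phenyl on C4 and C7, methoxy on C5, the carbonyl oxygen on C6, the lactone oxygen O1 on C7a and C3 on C3a; C3 also carries the 4-hydroxyphenyl ring. There is no stereocentre, since C3 is sp2; the only stereocentre met on the way (C3 of the reduced lactones) is transient. The fragile parts are the quinone methide (electrophilic, easily reduced, sensitive to base and nucleophiles), the aryl lactone, and, one step before the end, an acidic enolic hydroxyl on C5 beside a free phenol. The real difficulties are the crowding along C3(aryl)–C3a–C4(phenyl), the placing of three different oxygen functions (O5, O6 and O1 on C7a) on a fully substituted ring, and telling O5 from the phenolic oxygen. Two hydrogens below the target lies a benzenoid 3-arylbenzofuran-2(3H)-one in which C3 bears the 4-oxygenated phenyl ring, ring carbon C3a and the acyl carbon C2, whose ester oxygen O1 sits on C7a ortho to C3a. This Ar2CH–C(=O)–O–aryl array is what forms when an ortho hydroxyl captures a diarylketene, and the ketene is the Wolff product of a 2-diazo-1,2-diarylethanone; the key step uses this relationship.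

## Logic of the disconnections

17 to 16: the O5–CH3 bond is cut. O5–H in 16 is the most acidic proton of the molecule, because the enol is conjugated through C4=C5 and C3a=C3 with the lactone carbonyl, so the methyl group can be added last on the basis of acidity. The gain is that 16 needs no orthogonal protection of its two hydroxyls. The forward step must discriminate by acidity (a diazoalkane, no base), not by nucleophilicity.

16 to 14 through 15: no skeletal bond is cut. Two hydrogens are returned (to C3 and O6), O5 and O6 are tied into an isopropylidene ketal and the phenolic oxygen into a methoxymethyl acetal. The benzenoid, protected lactone 14 is robust and is the direct outcome of ketene capture. The forward step needs an acid that cleaves a catechol ketal without opening the lactone, and an oxidant that removes exactly two electrons.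

14 to 12 through 13: the O1–C2 bond and the bond from C3 to the 4-alkoxyphenyl ring are cut; that ring is put back on C2 and N2 is placed on C3. This removes the lactone ring and the crowded C3 in one stroke and leaves an open-chain 1,2-diarylethanone skeleton. The forward step needs the aryl shift to outrun carbene side reactions and needs the C7a hydroxyl free and ortho to the ketene-bearing carbon.

12 to 11 to 10: the O–H of C7a is masked as a silyl ether and the C=N2 unit is traced to the methylene of 10. The diazo group is introduced late because it tolerates little, and the phenol stays silylated until it is needed. The gain is an ordinary benzyl aryl ketone, 10. The forward steps need diazo transfer at a hindered methylene and a desilylation free of acid, metal and reductant.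

10 to 7 and 9: the C3a–CH2 bond is cut. This is the convergent cut; it divides the molecule into the hexasubstituted arene 7 and a simple aryl methyl ketone 9, and it makes the hindered aryl–carbon bond at a methylene, before C3 becomes crowded. The forward step is a palladium-catalysed enolate arylation at a di-ortho-substituted, electron-rich C–Br bond, with the neighbouring oxygen masked so that no benzofuran can form.

7 to 6 to 5: the O–Si bond and the C3a–Br bond are cut. The brominated carbon is the only unsubstituted position of the central ring of 5, so regiochemistry is not in question. The forward steps need monobromination without oxidation of the electron-rich phenol and silylation of a hydroxyl between two ortho groups.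

5 to 4 to 2 (with 3) to 1: the two ketal C–O bonds, the three acetyl groups and the C6–O bond are cut. The third oxygen is traced to acetoxylation of the symmetrical quinone 1, whose two free positions are equivalent. In 4 only one pair of hydroxyls is vicinal, so the ketal from 3 can form in one place only and leaves the C7a hydroxyl free.

9 to 8: the O–CH2 bond of the methoxymethyl ether is cut, leading to a commercial phenol. The protecting group must survive base, fluoride and light and fall in the final acid step.

## Other disconnections considered

Alternative 1: The cut is through the benzene ring itself, at C7a–C3a, with the ring traced to the 4-alkenyl-4-methoxycyclobutenone A1. In the forward key step, heating A1 would open the four-membered ring to a dienylketene; 6π electrocyclisation would join the ketene carbon (future C7a) to the alkene terminus (future C3a) and tautomerisation would give phenol A2.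
- In its favour: all six ring substituents are placed by the order of two organometallic additions to a squaric ester. The C5 methoxy group comes from methylating the tertiary alkoxide, so O5 (methyl) and O6 (isopropyl) are differentiated from the start. On this point the alternative is better than the chosen plan, which must methylate selectively at the end. The pericyclic cascade needs no light and no diazo compound, and as a ring-forming event it is at least as dependable as the Wolff step.
- Against it: A2 still lacks the acyl carbon C2. The silyloxy-bearing benzylic carbon would have to be ionised and homologated by one carbon (cyanide or carbonylation) beside the C4 phenyl group. That is an intermolecular substitution at the most crowded carbon, which the chosen plan avoids by an intramolecular 1,2-shift. The alkenyl-metal partner of defined geometry needs several steps, and three different ethers (isopropyl, benzyl, silyl) must be removed in order.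
- Comparison: better on the arene substitution pattern and the O5/O6 problem, worse at C3, and longer overall than the eleven steps of the chosen route.

Alternative 2: The cut is the aryl C–O bond O1–C7a, with both oxidations in the same operation. In the forward key step, DDQ would oxidise the C6 phenol of the diarylacetic acid A3 to the quinone methide C3=C3a; the carboxyl would add to C7a in a 5-exo-trig conjugate addition; the ring would re-aromatise and a second oxidation would give A4, the silyl ether of 17, which fluoride would convert into the target.
- In its favour: it is the shortest plan. No oxygen is needed on C7a at the outset and the target oxidation level is reached in the key step. The methoxy group can be put on the symmetrical diol A5, where either hydroxyl gives the same monoether. On step economy, on the methyl ether and on the absence of diazo chemistry the alternative is better than the chosen plan.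
- Against it: the carboxyl must attack ring carbon C7a while the most electrophilic site of the quinone methide is the exocyclic C3. A diarylacetic acid at that oxidation level can lose CO2 or take up water at C3, and two equivalents of oxidant act on an electron-rich product. Attaching the acetic acid carbon to the ring para to the free hydroxyl is itself a regiochemical question.
- Comparison: structurally simpler and shorter, mechanistically less secure in the key step than a Wolff shift in which only one group can migrate; equal in that the final deprotection is a single mild step.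

Alternative 3: The cuts are the C4–phenyl and C7–phenyl bonds. In the forward key step, the dibromo lactone A6 would couple twice with phenylboronic acid A8 under Pd(OAc)2 (divalent palladium reduced in situ to zerovalent palladium), a bulky biaryl phosphine and K3PO4 to give A7.
- In its favour: A6 could come in a few steps from a simple benzodioxolol, and the phenyl groups arrive late and could be varied. Suzuki coupling at di-ortho-substituted positions is more dependable than the ketone α-arylation of step 6; on this point the alternative is better. The step count would be equal or lower.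
- Against it: the C3–H of the lactone is acidic (its enol is a 2-hydroxybenzofuran). Under K3PO4 the enolate can be arylated by the C–Br bond of another molecule, the lactone can open and the pivalate can be lost. Both bromides sit between two ortho substituents on an electron-rich ring, and C4–Br is next to the aryl-bearing C3, so slow oxidative addition and protodebromination are to be feared. The pivalate needs base for its removal, which must happen before the quinone methide exists.
- Comparison: after A7 the end game (acid, oxidation, selective methylation) is the same as in the chosen plan, so the two are equal there. The alternative builds C3 first and the crowding afterwards; the chosen plan makes the hindered aryl–carbon bond at a methylene and creates C3 by migration.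

Key step: step 9

Remark: 16 and 17 are written as the para-quinone methide tautomers (C3=C3a, C6=O), assumed to be the stable forms; the target has no stereocentre, so the racemic C3 of 14 and 15 is of no consequence.

## Route

Step 1
Reactants: 1 2,5-diphenyl-1,4-benzoquinone
Product: 2 3,6-diphenylbenzene-1,2,4-triyl triacetate
Conditions: Ac2O, H2SO4 (cat.), 50 °C
Reagents that add atoms: acetic anhydride, CC(=O)OC(C)=O
Why: Thiele–Winter acetoxylation: acid-catalysed conjugate addition of the anhydride at an unsubstituted quinone carbon, enolisation and acetylation; the two free positions of 1 are equivalent by symmetry, so a single triacetate is expected.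

Step 2
Reactants: 2 3,6-diphenylbenzene-1,2,4-triyl triacetate; 3 2,2-dimethoxypropane
Product: 5 2,2-dimethyl-4,7-diphenyl-1,3-benzodioxol-5-ol, via 3,6-diphenylbenzene-1,2,4-triol 4 (not isolated)
Conditions: HCl (1.25 M in MeOH), 60 °C, Ar; evaporate; 3 (5 equiv), TsOH·H2O (5 mol %), toluene, reflux over 4 Å sieves, Ar
Reagents that add atoms: none
Why: Acid-catalysed transesterification frees the air-sensitive triol 4, which is ketalised at once by transketalisation with 3; only one pair of hydroxyls (future O5 and O6) is vicinal, so one five-membered cyclic ketal can form and the future C7a hydroxyl stays free.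

Step 3
Reactants: 5 2,2-dimethyl-4,7-diphenyl-1,3-benzodioxol-5-ol
Product: 6 6-bromo-2,2-dimethyl-4,7-diphenyl-1,3-benzodioxol-5-ol
Conditions: NBS (1.0 equiv), MeCN, 0 °C, dark
Reagents that add atoms: N-bromosuccinimide, O=C1CCC(=O)N1Br
Why: Electrophilic aromatic bromination; the single unsubstituted carbon of the central ring (future C3a) is ortho to the free hydroxyl and para to a ring oxygen and is far more activated than the phenyl rings.

Step 4
Reactants: 6 6-bromo-2,2-dimethyl-4,7-diphenyl-1,3-benzodioxol-5-ol
Product: 7 tert-butyl[(6-bromo-2,2-dimethyl-4,7-diphenyl-1,3-benzodioxol-5-yl)oxy]dimethylsilane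
Conditions: TBSOTf, 2,6-lutidine, CH2Cl2, 0 °C to 20 °C
Reagents that add atoms: tert-butyldimethylsilyl trifluoromethanesulfonate, CC(C)(C)[Si](C)(C)OS(=O)(=O)C(F)(F)F
Why: O-Silylation of a phenol flanked by two ortho groups calls for the reactive silyl triflate; the silyl ether prevents benzofuran formation in the palladium step and can later be removed by fluoride without acid.

Step 5
Reactants: 8 4'-hydroxyacetophenone
Product: 9 4'-(methoxymethoxy)acetophenone
Conditions: MOMCl, iPr2NEt, CH2Cl2, 0 °C to 20 °C
Reagents that add atoms: chloromethyl methyl ether, COCCl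
Why: O-Alkylation of the phenol with an α-chloro ether (Williamson type); the acetal is stable to base, fluoride and light and falls in the acid treatment of step 10.

Step 6
Reactants: 7 tert-butyl[(6-bromo-2,2-dimethyl-4,7-diphenyl-1,3-benzodioxol-5-yl)oxy]dimethylsilane; 9 4'-(methoxymethoxy)acetophenone
Product: 10 2-[6-(tert-butyldimethylsilyloxy)-2,2-dimethyl-4,7-diphenyl-1,3-benzodioxol-5-yl]-1-[4-(methoxymethoxy)phenyl]ethanone
Conditions: Pd(OAc)2 (5 mol %), XPhos (10 mol %), K3PO4 (2.5 equiv), 9 (1.5 equiv), toluene, 100 °C, Ar
Reagents that add atoms: none
Why: Palladium-catalysed α-arylation of a ketone enolate: zerovalent palladium (formed in situ from Pd(OAc)2 and the phosphine) inserts into the C–Br bond, the enolate is transferred and reductive elimination forms the C3a–CH2 bond; the bulky biaryl phosphine is chosen for the di-ortho-substituted bromide, the same crowding rules out a second arylation, and the mild phosphate base spares the aryl silyl ether.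

Step 7
Reactants: 10 2-[6-(tert-butyldimethylsilyloxy)-2,2-dimethyl-4,7-diphenyl-1,3-benzodioxol-5-yl]-1-[4-(methoxymethoxy)phenyl]ethanone
Product: 11 2-diazo-2-[6-(tert-butyldimethylsilyloxy)-2,2-dimethyl-4,7-diphenyl-1,3-benzodioxol-5-yl]-1-[4-(methoxymethoxy)phenyl]ethanone
Conditions: p-ABSA (1.3 equiv), DBU (1.5 equiv), MeCN, 0 °C to 20 °C, dark
Reagents that add atoms: 4-acetamidobenzenesulfonyl azide, CC(=O)Nc1ccc(cc1)S(=O)(=O)N=[N+]=[N-]
Why: Regitz diazo transfer: the benzylic ketone is acidic enough for DBU, the enolate attacks the terminal nitrogen of the sulfonyl azide and the triazene collapses to diazo ketone and sulfonamide; only the methylene can take up the diazo group, so its position is fixed.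

Step 8
Reactants: 11 2-diazo-2-[6-(tert-butyldimethylsilyloxy)-2,2-dimethyl-4,7-diphenyl-1,3-benzodioxol-5-yl]-1-[4-(methoxymethoxy)phenyl]ethanone
Product: 12 2-diazo-2-(6-hydroxy-2,2-dimethyl-4,7-diphenyl-1,3-benzodioxol-5-yl)-1-[4-(methoxymethoxy)phenyl]ethanone
Conditions: TBAF (1.1 equiv), AcOH (1.1 equiv), THF, 0 °C, dark; used at once
Reagents that add atoms: none
Why: Fluoride cleaves the aryl silyl ether through Si–F bond formation under acetic acid buffering; no mineral acid, metal or reductant touches the diazo group, and the acetal and ketal are inert.

Step 9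
Reactants: 12 2-diazo-2-(6-hydroxy-2,2-dimethyl-4,7-diphenyl-1,3-benzodioxol-5-yl)-1-[4-(methoxymethoxy)phenyl]ethanone
Product: 14 acetonide of 5,6-dihydroxy-3-[4-(methoxymethoxy)phenyl]-4,7-diphenylbenzofuran-2(3H)-one (racemic), via diarylketene 13 (not isolated)
Conditions: hν (365 nm LED), dry degassed toluene, 0.01 M, 20 °C
Reagents that add atoms: none
Why: Photochemical Wolff rearrangement: excitation expels N2 and, on the singlet surface, the 4-(methoxymethoxy)phenyl group shifts from the carbonyl carbon to the former diazo carbon (new C3–aryl bond), giving diarylketene 13. The closest known reaction type is the light-induced Wolff rearrangement of 2-diazo-1,2-diarylethanones to diarylketenes followed by intramolecular capture of the ketene by a hydroxyl group. The C7a hydroxyl, held ortho to C3a, adds in the ketene plane to the sp carbon C2 (new O1–C2 bond); the closure is a five-membered 5-exo-dig attack on the C=O of the cumulene and gives the enol (a 2-hydroxybenzofuran), which tautomerises to the lactone. C3 becomes a stereocentre only in that tautomerisation; protonation is uncontrolled, 14 is racemic and the centre is erased in step 10, so no control is needed. The step needs migration to beat carbene dimerisation, O–H insertion and attack on the neighbouring C4 phenyl ring; the migrating group is the only substituent on the carbonyl carbon and is an electron-rich aryl group of high migratory aptitude, and direct irradiation at high dilution favours the concerted singlet path. Ketene capture must be intramolecular; a dry aprotic solvent offers no competing nucleophile and the phenol oxygen is positioned for five-membered ring closure. The crowded C3 is thus assembled by an intramolecular 1,2-shift and not by an intermolecular substitution beside the C4 phenyl group.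

Step 10
Reactants: 14 acetonide of 5,6-dihydroxy-3-[4-(methoxymethoxy)phenyl]-4,7-diphenylbenzofuran-2(3H)-one (racemic)
Product: 16 5-hydroxy-3-(4-hydroxyphenyl)-4,7-diphenylbenzofuran-2,6-dione, via leuco triol lactone 15 (not isolated)
Conditions: TFA/H2O (9:1), 40 °C, Ar; evaporate; DDQ (1.05 equiv), 1,4-dioxane, 20 °C
Reagents that add atoms: none
Why: Aqueous acid hydrolyses the isopropylidene ketal and the methoxymethyl acetal while the aryl lactone is acid-stable; DDQ dehydrogenation of the catechol then gives the ortho-quinone, which tautomerises (C3–H to O5) to the extended para-quinone methide, and the C3 stereocentre disappears.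

Step 11
Reactants: 16 5-hydroxy-3-(4-hydroxyphenyl)-4,7-diphenylbenzofuran-2,6-dione
Product: 17 3-(4-hydroxyphenyl)-5-methoxy-4,7-diphenylbenzofuran-2,6-dione
Conditions: TMSCHN2 (1.05 equiv, 2 M in hexanes), toluene/MeOH (4:1), 0 °C
Reagents that add atoms: (trimethylsilyl)diazomethane, C[Si](C)(C)C=[N+]=[N-]
Why: O-Methylation by a diazoalkane starts with protonation of the reagent, so the more acidic hydroxyl reacts first; O5–H is a doubly vinylogous carboxylic acid (conjugated with the lactone carbonyl through C4=C5 and C3a=C3) whereas the other hydroxyl is a phenol on a twisted ring, and one equivalent of this non-explosive diazomethane surrogate should stop at the monomethyl ether.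

## Compound list

1 | 2,5-diphenyl-1,4-benzoquinone | O=C1C=C(c2ccccc2)C(=O)C=C1c1ccccc1 | starting material
2 | 3,6-diphenylbenzene-1,2,4-triyl triacetate | CC(=O)Oc1cc(-c2ccccc2)c(OC(C)=O)c(OC(C)=O)c1-c1ccccc1 | intermediate
3 | 2,2-dimethoxypropane | COC(C)(C)OC | starting material
4 | 3,6-diphenylbenzene-1,2,4-triol | Oc1cc(-c2ccccc2)c(O)c(O)c1-c1ccccc1 | intermediate (not isolated)
5 | 2,2-dimethyl-4,7-diphenyl-1,3-benzodioxol-5-ol | CC1(C)Oc2c(O1)c(-c1ccccc1)c(O)cc2-c1ccccc1 | intermediate
6 | 6-bromo-2,2-dimethyl-4,7-diphenyl-1,3-benzodioxol-5-ol | CC1(C)Oc2c(O1)c(-c1ccccc1)c(O)c(Br)c2-c1ccccc1 | intermediate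
7 | tert-butyl[(6-bromo-2,2-dimethyl-4,7-diphenyl-1,3-benzodioxol-5-yl)oxy]dimethylsilane | CC1(C)Oc2c(O1)c(-c1ccccc1)c(O[Si](C)(C)C(C)(C)C)c(Br)c2-c1ccccc1 | intermediate
8 | 4'-hydroxyacetophenone | CC(=O)c1ccc(O)cc1 | starting material
9 | 4'-(methoxymethoxy)acetophenone | CC(=O)c1ccc(OCOC)cc1 | intermediate
10 | 2-[6-(tert-butyldimethylsilyloxy)-2,2-dimethyl-4,7-diphenyl-1,3-benzodioxol-5-yl]-1-[4-(methoxymethoxy)phenyl]ethanone | CC1(C)Oc2c(O1)c(-c1ccccc1)c(O[Si](C)(C)C(C)(C)C)c(CC(=O)c1ccc(OCOC)cc1)c2-c1ccccc1 | intermediate
11 | 2-diazo-2-[6-(tert-butyldimethylsilyloxy)-2,2-dimethyl-4,7-diphenyl-1,3-benzodioxol-5-yl]-1-[4-(methoxymethoxy)phenyl]ethanone | CC1(C)Oc2c(O1)c(-c1ccccc1)c(O[Si](C)(C)C(C)(C)C)c(C(=[N+]=[N-])C(=O)c1ccc(OCOC)cc1)c2-c1ccccc1 | intermediate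
12 | 2-diazo-2-(6-hydroxy-2,2-dimethyl-4,7-diphenyl-1,3-benzodioxol-5-yl)-1-[4-(methoxymethoxy)phenyl]ethanone | CC1(C)Oc2c(O1)c(-c1ccccc1)c(O)c(C(=[N+]=[N-])C(=O)c1ccc(OCOC)cc1)c2-c1ccccc1 | intermediate (precursor of the key step)
13 | 2-(6-hydroxy-2,2-dimethyl-4,7-diphenyl-1,3-benzodioxol-5-yl)-2-[4-(methoxymethoxy)phenyl]ethenone | CC1(C)Oc2c(O1)c(-c1ccccc1)c(O)c(C(=C=O)c1ccc(OCOC)cc1)c2-c1ccccc1 | intermediate (not isolated)
14 | acetonide of 5,6-dihydroxy-3-[4-(methoxymethoxy)phenyl]-4,7-diphenylbenzofuran-2(3H)-one (racemic) | CC1(C)Oc2c(O1)c(-c1ccccc1)c1OC(=O)C(c3ccc(OCOC)cc3)c1c2-c1ccccc1 | intermediate (product of the key step)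
15 | 5,6-dihydroxy-3-(4-hydroxyphenyl)-4,7-diphenylbenzofuran-2(3H)-one (racemic) | O=C1Oc2c(-c3ccccc3)c(O)c(O)c(-c3ccccc3)c2C1c1ccc(O)cc1 | intermediate (not isolated)
16 | 5-hydroxy-3-(4-hydroxyphenyl)-4,7-diphenylbenzofuran-2,6-dione | OC1=C(c2ccccc2)C2=C(c3ccc(O)cc3)C(=O)OC2=C(c2ccccc2)C1=O | intermediate
17 | 3-(4-hydroxyphenyl)-5-methoxy-4,7-diphenylbenzofuran-2,6-dione | COC1=C(c2ccccc2)C2=C(c3ccc(O)cc3)C(=O)OC2=C(c2ccccc2)C1=O | target

## Step count and least certain steps

Total: 11 steps. Longest linear sequence: 10 steps (steps 1 to 4 and 6 to 11, from 1); step 5 is a one-step side branch.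

Step 9 (key step). The most likely failure is carbene chemistry outrunning the 1,2-aryl shift: cyclisation onto the neighbouring C4 phenyl ring or dimerisation. The diazo carbon sits on a ring twisted out of conjugation, and the geometry needed for concerted migration may be poorly populated. Slow lactonisation of a hindered ketene, leaving it to dimerise or to be hydrolysed, is the second concern. The fallback leaves the diazo ketone manifold and forms the same lactone skeleton by an acid-mediated Friedel–Crafts alkylation and lactonisation. Phenol 5 is heated with commercial 4-hydroxymandelic acid and TsOH in acetic acid. The benzylic cation attacks the only free ring position, ortho to the hydroxyl, and the hydroxy acid closes to the acetonide of 5,6-dihydroxy-3-(4-hydroxyphenyl)-4,7-diphenylbenzofuran-2(3H)-one F1. Under the conditions of step 10, F1 rejoins the route at 16.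

Step 6. The most likely failure is a stalled coupling: slow oxidative addition and reductive elimination at a bromide flanked by phenyl and silyloxy groups on an electron-rich ring. Protodebromination and base-induced loss of the silyl group may accompany it, and loss of the silyl group would open the way to benzofuran formation. The fallback sets out from 5 and makes the C3a–CH2 bond by a Claisen rearrangement instead of a metal-catalysed coupling.
- O-Allylation (allyl bromide, K2CO3, acetone) should give 2,2-dimethyl-4,7-diphenyl-5-(prop-2-en-1-yloxy)-1,3-benzodioxole F2.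
- Heating (N,N-diethylaniline, 190 °C) should move the allyl group to the only open ortho position, giving 2,2-dimethyl-4,7-diphenyl-6-(prop-2-en-1-yl)-1,3-benzodioxol-5-ol F3.
- Silylation as in step 4 gives tert-butyl{[2,2-dimethyl-4,7-diphenyl-6-(prop-2-en-1-yl)-1,3-benzodioxol-5-yl]oxy}dimethylsilane F4.
- Lemieux–Johnson cleavage (OsO4 cat., NaIO4, 2,6-lutidine) gives 2-[6-(tert-butyldimethylsilyloxy)-2,2-dimethyl-4,7-diphenyl-1,3-benzodioxol-5-yl]acetaldehyde F5.
- Addition of 4-(methoxymethoxy)phenylmagnesium bromide at −78 °C gives 2-[6-(tert-butyldimethylsilyloxy)-2,2-dimethyl-4,7-diphenyl-1,3-benzodioxol-5-yl]-1-[4-(methoxymethoxy)phenyl]ethanol (racemic) F6.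
- Dess–Martin oxidation returns to the route at 10.

Step 7. The most likely failure is incomplete diazo transfer: the enolate carbon is shielded by the di-ortho-substituted ring and the bulky sulfonyl azide may not reach it, with silyl loss on forcing. The fallback sets out from 10 and introduces nitrogen with a small electrophile. Nitrosation of the lithium enolate (LiHMDS, isoamyl nitrite, THF, −78 °C) should give 2-[6-(tert-butyldimethylsilyloxy)-2,2-dimethyl-4,7-diphenyl-1,3-benzodioxol-5-yl]-2-(hydroxyimino)-1-[4-(methoxymethoxy)phenyl]ethanone F7. The Forster reaction (chloramine from aqueous NH3 and NaOCl, 0 °C) then converts the oxime into the diazo group and returns to the route at 11.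

Step 11. The most likely failure is loss of chemoselectivity: methylation of the phenolic oxygen as well, or first if conjugation with the quinone methide makes that phenol more acidic than assumed. Conjugate addition of methanol is a further risk. The fallback sets out from 16 and differentiates the two hydroxyls with silicon.
- TBSCl and imidazole in DMF silylate both, giving 5-(tert-butyldimethylsilyloxy)-3-[4-(tert-butyldimethylsilyloxy)phenyl]-4,7-diphenylbenzofuran-2,6-dione F8.
- The silyl group on O5 is a vinylogous silyl ester and should be hydrolysed selectively (AcOH, THF, water) to 5-hydroxy-3-[4-(tert-butyldimethylsilyloxy)phenyl]-4,7-diphenylbenzofuran-2,6-dione F9.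
- TMSCHN2 then has only O5–H to methylate and gives 3-[4-(tert-butyldimethylsilyloxy)phenyl]-5-methoxy-4,7-diphenylbenzofuran-2,6-dione F10.
- HF·pyridine in THF at 0 °C removes the aryl silyl ether and arrives at 17.

## Further compounds

F1 | step 9 | acetonide of 5,6-dihydroxy-3-(4-hydroxyphenyl)-4,7-diphenylbenzofuran-2(3H)-one (racemic) | CC1(C)Oc2c(O1)c(-c1ccccc1)c1OC(=O)C(c3ccc(O)cc3)c1c2-c1ccccc1
F2 | step 6 | 2,2-dimethyl-4,7-diphenyl-5-(prop-2-en-1-yloxy)-1,3-benzodioxole | C=CCOc1cc(-c2ccccc2)c2OC(C)(C)Oc2c1-c1ccccc1
F3 | step 6 | 2,2-dimethyl-4,7-diphenyl-6-(prop-2-en-1-yl)-1,3-benzodioxol-5-ol | C=CCc1c(O)c(-c2ccccc2)c2OC(C)(C)Oc2c1-c1ccccc1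
F4 | step 6 | tert-butyl{[2,2-dimethyl-4,7-diphenyl-6-(prop-2-en-1-yl)-1,3-benzodioxol-5-yl]oxy}dimethylsilane | C=CCc1c(O[Si](C)(C)C(C)(C)C)c(-c2ccccc2)c2OC(C)(C)Oc2c1-c1ccccc1
F5 | step 6 | 2-[6-(tert-butyldimethylsilyloxy)-2,2-dimethyl-4,7-diphenyl-1,3-benzodioxol-5-yl]acetaldehyde | O=CCc1c(O[Si](C)(C)C(C)(C)C)c(-c2ccccc2)c2OC(C)(C)Oc2c1-c1ccccc1
F6 | step 6 | 2-[6-(tert-butyldimethylsilyloxy)-2,2-dimethyl-4,7-diphenyl-1,3-benzodioxol-5-yl]-1-[4-(methoxymethoxy)phenyl]ethanol (racemic) | COCOc1ccc(cc1)C(O)Cc1c(O[Si](C)(C)C(C)(C)C)c(-c2ccccc2)c2OC(C)(C)Oc2c1-c1ccccc1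
F7 | step 7 | 2-[6-(tert-butyldimethylsilyloxy)-2,2-dimethyl-4,7-diphenyl-1,3-benzodioxol-5-yl]-2-(hydroxyimino)-1-[4-(methoxymethoxy)phenyl]ethanone (oxime geometry not defined) | COCOc1ccc(cc1)C(=O)C(=NO)c1c(O[Si](C)(C)C(C)(C)C)c(-c2ccccc2)c2OC(C)(C)Oc2c1-c1ccccc1
F8 | step 11 | 5-(tert-butyldimethylsilyloxy)-3-[4-(tert-butyldimethylsilyloxy)phenyl]-4,7-diphenylbenzofuran-2,6-dione | CC(C)(C)[Si](C)(C)OC1=C(c2ccccc2)C2=C(c3ccc(O[Si](C)(C)C(C)(C)C)cc3)C(=O)OC2=C(c2ccccc2)C1=O
F9 | step 11 | 5-hydroxy-3-[4-(tert-butyldimethylsilyloxy)phenyl]-4,7-diphenylbenzofuran-2,6-dione | OC1=C(c2ccccc2)C2=C(c3ccc(O[Si](C)(C)C(C)(C)C)cc3)C(=O)OC2=C(c2ccccc2)C1=O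
F10 | step 11 | 3-[4-(tert-butyldimethylsilyloxy)phenyl]-5-methoxy-4,7-diphenylbenzofuran-2,6-dione | COC1=C(c2ccccc2)C2=C(c3ccc(O[Si](C)(C)C(C)(C)C)cc3)C(=O)OC2=C(c2ccccc2)C1=O
A1 | alternative 1 | 4-[(E)-3-[4-(benzyloxy)phenyl]-3-(tert-butyldimethylsilyloxy)-1-phenylprop-1-en-1-yl]-3-isopropoxy-4-methoxy-2-phenylcyclobut-2-en-1-one (racemic, mixture of diastereomers) | COC1(/C(c2ccccc2)=C/C(O[Si](C)(C)C(C)(C)C)c2ccc(OCc3ccccc3)cc2)C(OC(C)C)=C(c2ccccc2)C1=O
A2 | alternative 1 | 2-[[4-(benzyloxy)phenyl](tert-butyldimethylsilyloxy)methyl]-5-isopropoxy-4-methoxy-3,6-diphenylphenol (racemic) | COc1c(OC(C)C)c(-c2ccccc2)c(O)c(C(O[Si](C)(C)C(C)(C)C)c2ccc(OCc3ccccc3)cc2)c1-c1ccccc1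
A3 | alternative 2 | 2-[4-(tert-butyldimethylsilyloxy)phenyl]-2-(4-hydroxy-3-methoxy-2,5-diphenylphenyl)acetic acid (racemic) | COc1c(O)c(-c2ccccc2)cc(C(C(=O)O)c2ccc(O[Si](C)(C)C(C)(C)C)cc2)c1-c1ccccc1
A4 | alternative 2 | 3-[4-(tert-butyldimethylsilyloxy)phenyl]-5-methoxy-4,7-diphenylbenzofuran-2,6-dione | COC1=C(c2ccccc2)C2=C(c3ccc(O[Si](C)(C)C(C)(C)C)cc3)C(=O)OC2=C(c2ccccc2)C1=O
A5 | alternative 2 | 3,6-diphenylbenzene-1,2-diol | Oc1c(O)c(-c2ccccc2)ccc1-c1ccccc1
A6 | alternative 3 | acetonide of 4,7-dibromo-5,6-dihydroxy-3-[4-(pivaloyloxy)phenyl]benzofuran-2(3H)-one (racemic) | CC1(C)Oc2c(O1)c(Br)c1OC(=O)C(c3ccc(OC(=O)C(C)(C)C)cc3)c1c2Br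
A7 | alternative 3 | acetonide of 5,6-dihydroxy-4,7-diphenyl-3-[4-(pivaloyloxy)phenyl]benzofuran-2(3H)-one (racemic) | CC1(C)Oc2c(O1)c(-c1ccccc1)c1OC(=O)C(c3ccc(OC(=O)C(C)(C)C)cc3)c1c2-c1ccccc1
A8 | alternative 3 | phenylboronic acid | OB(O)c1ccccc1
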